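**Retrosynthetic overview**
- Feature: in the γ-lactone (O1, C2, C3, C4, C5) the oxygens on C3 and C5 are 1,3-related across C4, and C3 and C5 are flanked by C2 and by the benzylic CH2. This is cis-cyclopent-4-ene-1,3-diol with its C=C cut, C2 and the benzylic carbon being the two former alkene carbons.
- Benzyl C(sp3)–C(sp2) bond: nickel/photoredox cross-electrophile coupling of a 5-bromomethyl lactone with bromobenzene; CH2Br from CH2OH, CH2OH from the CO2H of a lactone acid.
- Lactone acid: O1–C2 lactonisation of a hydroxy diacid released by ozonolysis with oxidative work-up of the mono-aroylated cyclopentenediol. This γ-lactone is the only ring made in the route and it closes in the key step.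
- Mono-aroylated diol: aroylation, then selective deacetylation, of the commercial desymmetrised monoacetate; both stereocentres are bought as a cis pair and only carried through.

Key step: step 3

Assumption: the (1R,4S)-monoacetate (free hydroxyl on the R carbon, acetate on the S carbon) is taken as the commercial, enantiopure enantiomer; the target is the (3R,5R) trans-lactone that the SMILES encodes.

**Step 1**
Reactants: 1 (1R,4S)-cis-4-acetoxy-2-cyclopenten-1-ol; 2 3,4-dimethoxybenzoyl chloride
Product: 3 (1R,4S)-4-acetoxycyclopent-2-en-1-yl 3,4-dimethoxybenzoate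
Conditions: Et3N, DMAP (cat.), CH2Cl2, 0 °C to rt
Reagents that add atoms: none
Why: DMAP-catalysed acylation (nucleophilic acyl substitution through the acylpyridinium ion) of the only free hydroxyl touches neither C–O stereocentre, so the cis-(1R,4S) array of 1 is kept with the aroyl group on the R carbon.

**Step 2**
Reactants: 3 (1R,4S)-4-acetoxycyclopent-2-en-1-yl 3,4-dimethoxybenzoate
Product: 4 (1R,4S)-4-hydroxycyclopent-2-en-1-yl 3,4-dimethoxybenzoate
Conditions: K2CO3 (0.2 equiv), MeOH, −10 to 0 °C; AcOH quench
Reagents that add atoms: none
Why: Carbonate-catalysed transesterification (Zemplén-type methanolysis) should remove the unhindered, more electrophilic acetate well before the conjugated, donor-substituted aroyl ester, with acyl–oxygen cleavage leaving both stereocentres intact; low temperature and an early acid quench keep the freed alkoxide from attacking the aroyl group across the ring.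

**Step 3**
Reactants: 4 (1R,4S)-4-hydroxycyclopent-2-en-1-yl 3,4-dimethoxybenzoate
Product: 7 (2S,4R)-4-[(3,4-dimethoxybenzoyl)oxy]-5-oxotetrahydrofuran-2-carboxylic acid, via secondary ozonide 5 (not isolated), via hydroxy diacid 6 (not isolated)
Conditions: O3/O2, CH2Cl2, Sudan Red 7B, −78 °C; N2 purge; solvent exchanged to HCO2H, 30% aq. H2O2, 0 to 40 °C; evaporation from PhMe
Reagents that add atoms: ozone, O=[O+][O-]; hydrogen peroxide, OO
Why: Ozone adds to the only C=C bond by 1,3-dipolar cycloaddition and the primary ozonide rearranges (Criegee mechanism) to secondary ozonide 5, which performic acid formed from HCO2H and H2O2 oxidises at both former alkene carbons to carboxyl groups, giving hydroxy diacid 6; this is the classical ozonolysis of a cycloalkene with oxidative work-up to an α,ω-diacid. The γ-lactone ring then closes by acid-catalysed 5-exo-trig acyl substitution of the free hydroxyl on the 1,4-related carboxyl (the one on the aroyloxy-bearing carbon), closure on the adjacent carboxyl being a three-membered ring. No stereocentre is made or broken: both carbinol C–O bonds stay intact, so the cis-(1R,4S) pair of 4 becomes the trans-(2S,4R) pair of 7. The step needs chemoselectivity for the alkene over the dimethoxyarene, which the ester carbonyl on that ring, the low temperature and dosing of ozone to the indicator end point should secure. It also needs the two ends of a nearly symmetrical diacid to be told apart, which follows from only one oxygen being free, so that the unacylated oxygen fixes which carboxyl becomes the lactone carbonyl and hence the enantiomer. Ring closure in strong acid should outrun a 1,3-aroyl shift, the one event that could erode enantiopurity.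

**Step 4**
Reactants: 7 (2S,4R)-4-[(3,4-dimethoxybenzoyl)oxy]-5-oxotetrahydrofuran-2-carboxylic acid
Product: 8 (3R,5S)-5-(hydroxymethyl)-2-oxotetrahydrofuran-3-yl 3,4-dimethoxybenzoate
Conditions: BH3·SMe2, THF, 0 °C to rt; MeOH quench
Reagents that add atoms: none
Why: Chemoselective borane reduction of a carboxylic acid: the free acid is reduced through its acyloxyborane far faster than the lactone or the aryl ester, and no stereocentre is involved.

**Step 5**
Reactants: 8 (3R,5S)-5-(hydroxymethyl)-2-oxotetrahydrofuran-3-yl 3,4-dimethoxybenzoate
Product: 9 (3R,5S)-5-(bromomethyl)-2-oxotetrahydrofuran-3-yl 3,4-dimethoxybenzoate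
Conditions: CBr4, PPh3, CH2Cl2, 0 °C
Reagents that add atoms: carbon tetrabromide, BrC(Br)(Br)Br
Why: Appel reaction: the primary alcohol is activated as its alkoxyphosphonium salt and displaced by bromide in an SN2 step at the exocyclic CH2, leaving both ring stereocentres untouched.

**Step 6**
Reactants: 9 (3R,5S)-5-(bromomethyl)-2-oxotetrahydrofuran-3-yl 3,4-dimethoxybenzoate; 10 bromobenzene
Product: 11 (3R,5R)-5-benzyl-2-oxotetrahydrofuran-3-yl 3,4-dimethoxybenzoate (trichoderolide F)
Conditions: PhBr (2 equiv), [Ir(dF(CF3)ppy)2(dtbbpy)]PF6 (1 mol%), NiCl2·DME (5 mol%), dtbbpy (5 mol%), (Me3Si)3SiH, Na2CO3, DME, blue LEDs, rt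
Reagents that add atoms: none
Why: Silyl-radical-mediated nickel/photoredox cross-electrophile coupling: the tris(trimethylsilyl)silyl radical abstracts bromine from the primary bromide, the exocyclic alkyl radical is captured by the aryl nickel bromide formed from bromobenzene and zerovalent nickel, and C(sp3)–C(sp2) reductive elimination from trivalent nickel forms the benzyl group without a metal reductant that could trigger β-elimination of the lactone carboxylate; the radical carbon is not stereogenic, so C3 and C5 are unchanged (the C5 descriptor changes from S to R only through the priority switch).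

**Compound list**
1 | (1R,4S)-cis-4-acetoxy-2-cyclopenten-1-ol | CC(=O)O[C@H]1C[C@@H](O)C=C1 | starting material
2 | 3,4-dimethoxybenzoyl chloride | COc1ccc(C(Cl)=O)cc1OC | starting material
3 | (1R,4S)-4-acetoxycyclopent-2-en-1-yl 3,4-dimethoxybenzoate | COc1ccc(C(=O)O[C@@H]2C[C@H](OC(C)=O)C=C2)cc1OC | intermediate
4 | (1R,4S)-4-hydroxycyclopent-2-en-1-yl 3,4-dimethoxybenzoate | COc1ccc(C(=O)O[C@@H]2C[C@H](O)C=C2)cc1OC | intermediate
5 | secondary ozonide, (2R,4S)-4-hydroxy-6,7,8-trioxabicyclo[3.2.1]octan-2-yl 3,4-dimethoxybenzoate (bridgehead configuration not specified) | COc1ccc(C(=O)O[C@@H]2C[C@H](O)C3OOC2O3)cc1OC | intermediate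
6 | hydroxy diacid, (2R,4S)-2-[(3,4-dimethoxybenzoyl)oxy]-4-hydroxypentanedioic acid | COc1ccc(C(=O)O[C@@H](C(=O)O)C[C@H](O)C(=O)O)cc1OC | intermediate
7 | (2S,4R)-4-[(3,4-dimethoxybenzoyl)oxy]-5-oxotetrahydrofuran-2-carboxylic acid | COc1ccc(C(=O)O[C@@H]2C[C@@H](C(=O)O)OC2=O)cc1OC | intermediate
8 | (3R,5S)-5-(hydroxymethyl)-2-oxotetrahydrofuran-3-yl 3,4-dimethoxybenzoate | COc1ccc(C(=O)O[C@@H]2C[C@@H](CO)OC2=O)cc1OC | intermediate
9 | (3R,5S)-5-(bromomethyl)-2-oxotetrahydrofuran-3-yl 3,4-dimethoxybenzoate | COc1ccc(C(=O)O[C@@H]2C[C@@H](CBr)OC2=O)cc1OC | intermediate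
10 | bromobenzene | Brc1ccccc1 | starting material
11 | (3R,5R)-5-benzyl-2-oxotetrahydrofuran-3-yl 3,4-dimethoxybenzoate (trichoderolide F) | COc1ccc(C(=O)O[C@@H]2C[C@@H](Cc3ccccc3)OC2=O)cc1OC | target

**Step count**
Total steps: 6. Longest linear sequence: 6 steps (1 to 11).

**Steps most likely to fail**

Step 3. What may go wrong:
- ozone attacking the dimethoxyarene once the alkene is consumed;
- abnormal peracid oxidation of the α-oxygenated termini, with loss of a carbon by Baeyer–Villiger-type migration;
- a 1,3-aroyl shift in the open hydroxy diacid before ring closure, which would lower enantiopurity.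

Fallback, setting out from 4 and returning at 7: the ring is closed at the aldehyde oxidation level so that no open hydroxy diacid and no peracid are involved. Ozonolysis of 4 in CH2Cl2/MeOH at −78 °C with Me2S work-up should give the hydroxy dialdehyde, which is expected to close at once to the lactol aldehyde (3R,5S)-5-formyl-2-hydroxytetrahydrofuran-3-yl 3,4-dimethoxybenzoate F1. The hydroxyl can reach only the distal formyl group, so the regiochemistry is fixed there. Oxoammonium oxidation of F1 with TEMPO (cat.) and PhI(OAc)2 in MeCN/H2O should then take the lactol to the lactone and the formyl group, through its hydrate, to the acid, giving 7.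

Step 6. What may go wrong:
- β-elimination of the lactone carboxylate from an alkylnickel intermediate, opening the ring to a pentenoic acid;
- hydrodebromination of the alkyl bromide by the silane;
- homocoupling of bromobenzene.

Fallback, setting out from 8 and returning at 11: a polar copper-mediated substitution replaces the radical coupling. Alcohol 8 with Tf2O and 2,6-lutidine in CH2Cl2 at −78 °C should give the primary triflate (3R,5S)-2-oxo-5-{[(trifluoromethanesulfonyl)oxy]methyl}tetrahydrofuran-3-yl 3,4-dimethoxybenzoate F2. Displacement with Ph2CuLi (from PhLi and CuBr·SMe2) in THF at −78 °C, where a primary triflate should react faster than either ester, would deliver 11 directly.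

Step 2. What may go wrong:
- competing methanolysis of the aroyl ester;
- base-mediated 1,3-aroyl shift between the two cis oxygens, which would lower both yield and enantiopurity.

Fallback, setting out from 3 and returning at 7 (compound 4 is bypassed): the order of deacetylation and ring cleavage is reversed so that the hydroxyl is never free under basic conditions. Ozonolysis of 3 (O3, CH2Cl2, −78 °C; then HCO2H/H2O2) should give (2S,4R)-2-acetoxy-4-[(3,4-dimethoxybenzoyl)oxy]pentanedioic acid F3. Aqueous acid (1 M HCl, dioxane, 50 °C) should then hydrolyse the acetate faster than the aroyl ester, and the freed hydroxyl should lactonise in the same medium to 7.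

**Further compounds**
F1 | step 3 | (3R,5S)-5-formyl-2-hydroxytetrahydrofuran-3-yl 3,4-dimethoxybenzoate (anomeric mixture) | COc1ccc(C(=O)O[C@@H]2C[C@@H](C=O)OC2O)cc1OC
F2 | step 6 | (3R,5S)-2-oxo-5-{[(trifluoromethanesulfonyl)oxy]methyl}tetrahydrofuran-3-yl 3,4-dimethoxybenzoate | COc1ccc(C(=O)O[C@@H]2C[C@@H](COS(=O)(=O)C(F)(F)F)OC2=O)cc1OC
F3 | step 2 | (2S,4R)-2-acetoxy-4-[(3,4-dimethoxybenzoyl)oxy]pentanedioic acid | COc1ccc(C(=O)O[C@@H](C(=O)O)C[C@H](OC(C)=O)C(=O)O)cc1OC
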